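**Retrosynthetic overview**
1. The C3–C1′ bond (lactone α-carbon to the hydroxy-keto dienyl chain) is cut last: nickel-catalysed radical cross-electrophile coupling of α-bromolactone 21 with dienyl iodide 29. The planar α-lactonyl radical is captured trans to the 4-methyl group, which sets C3.
2. 29 comes from dienal 25 and but-3-en-2-one by a borane-mediated reductive syn-aldol; 25 comes from (E)-pent-2-en-4-yn-1-ol by carboalumination–iodination and oxidation.
3. 21 comes from lactone 18 by α-bromination; 18 from iodolactone 14 and alkenylboronate 17 by Suzuki coupling; 17 from (E)-1-bromohept-2-ene by copper-catalysed asymmetric allylic methylation and cross-metathesis.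
4. The only ring, the γ-lactone, is closed early (14) by oxidative lactonisation of diol 12; its C4/C5 stereocentres come from anti-crotylboration of iodoenal 4 (from propargyl alcohol).

Assumption: the facial sense of (R,R)-Taniaphos (step 6) and of the (−)-α-pinene-derived boron enolate (step 12) is taken by analogy with cinnamyl bromide methylation and with crotylboration by the same borane; if either runs the other way, the mirror-image ligand or borane is used.

Step 1
Reactants: 1 prop-2-yn-1-ol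
Product: 3 (E)-3-iodo-2-methylprop-2-en-1-ol, via alkenylalane 2 (not isolated)
Conditions: AlMe3 (3 equiv), Cp2ZrCl2 (0.25 equiv), CH2Cl2, 0 °C to rt; then I2, THF, −30 to 0 °C
Reagents that add atoms: trimethylaluminium C[Al](C)C; iodine [I][I]
Why: Negishi zirconium-catalysed carboalumination adds methyl and aluminium syn across the alkyne with methyl on the internal carbon, and iodinolysis of the C–Al bond with retention fixes the E vinyl iodide.

Step 2
Reactants: 3 (E)-3-iodo-2-methylprop-2-en-1-ol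
Product: 4 (E)-3-iodo-2-methylprop-2-enal
Conditions: MnO2 (15 equiv), CH2Cl2, rt; filtered and used as a solution
Reagents that add atoms: none
Why: MnO2 allylic oxidation stops at the enal and leaves the vinyl iodide and the alkene geometry untouched.

Step 3
Reactants: 4 (E)-3-iodo-2-methylprop-2-enal; 5 (E)-but-2-ene
Product: 10 (1E,3S,4S)-1-iodo-2,4-dimethylhexa-1,5-dien-3-ol, via crotylpotassium 6 (not isolated), via borate complex 7 (not isolated), via crotylborane 8 (not isolated), via borinate ester 9 (not isolated)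
Conditions: 5 (2 equiv), KOtBu, n-BuLi, THF, −78 to −45 °C; (−)-Ipc2BOMe [from (+)-α-pinene], −78 °C; BF3·OEt2, −78 °C; 4, −78 °C, 4 h; NaOH, H2O2, 0 °C to rt
Reagents that add atoms: none
Why: Brown crotylboration through a closed chair transition state, in which the E-crotyl unit gives the 3,4-anti relationship and the isopinocampheyl groups from (+)-α-pinene direct attack on the Si face of the aldehyde, giving 3S,4S.

Step 4
Reactants: 10 (1E,3S,4S)-1-iodo-2,4-dimethylhexa-1,5-dien-3-ol
Product: 12 (3S,4S,5E)-6-iodo-3,5-dimethylhex-5-ene-1,4-diol, via bis-borane adduct 11 (not isolated)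
Conditions: 9-BBN (2.2 equiv), THF, 0 °C to rt; then NaOH, H2O2, 0 °C
Reagents that add atoms: hydrogen peroxide OO
Why: Hydroboration–oxidation with 9-BBN is anti-Markovnikov and takes only the monosubstituted alkene, the trisubstituted vinyl iodide being inert, so both stereocentres are carried through unchanged.

Step 5
Reactants: 12 (3S,4S,5E)-6-iodo-3,5-dimethylhex-5-ene-1,4-diol
Product: 14 (4S,5S)-5-[(1E)-1-iodoprop-1-en-2-yl]-4-methyloxolan-2-one, via lactol 13 (not isolated)
Conditions: TEMPO (0.2 equiv), PhI(OAc)2 (2.5 equiv), CH2Cl2, rt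
Reagents that add atoms: none
Why: TEMPO/PhI(OAc)2 oxidative lactonisation oxidises the primary alcohol selectively, the aldehyde is trapped by the secondary hydroxyl as a lactol and oxidised on to the lactone, so the anti pair of step 3 becomes the 4,5-trans ring pair without being touched.

Step 6
Reactants: 15 (E)-1-bromohept-2-ene
Product: 16 (R)-3-methylhept-1-ene
Conditions: MeMgBr (1.2 equiv), CuBr·SMe2 (1 mol%), (R,R)-Taniaphos (C43H39FeNP2, 1.2 mol%), CH2Cl2, −75 °C
Reagents that add atoms: methylmagnesium bromide C[Mg]Br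
Why: Copper-catalysed asymmetric allylic alkylation (SN2′) delivers methyl to the γ-carbon of the allylic bromide under control of the chiral diphosphine–copper complex, creating the R methyl-bearing centre next to a terminal vinyl group.

Step 7
Reactants: 16 (R)-3-methylhept-1-ene
Product: 17 2-[(1E,3R)-3-methylhept-1-en-1-yl]-4,4,5,5-tetramethyl-1,3,2-dioxaborolane
Conditions: vinylboronic acid pinacol ester (2 equiv), second-generation Hoveyda–Grubbs catalyst (C31H38Cl2N2ORu, 5 mol%), CH2Cl2, 40 °C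
Reagents that add atoms: vinylboronic acid pinacol ester C=CB1OC(C)(C)C(C)(C)O1
Why: Olefin cross-metathesis of an α-branched terminal alkene with the vinylboronate gives the E-alkenylboronate with loss of ethene and does not touch the allylic stereocentre.

Step 8
Reactants: 14 (4S,5S)-5-[(1E)-1-iodoprop-1-en-2-yl]-4-methyloxolan-2-one; 17 2-[(1E,3R)-3-methylhept-1-en-1-yl]-4,4,5,5-tetramethyl-1,3,2-dioxaborolane
Product: 18 (4S,5S)-4-methyl-5-[(2E,4E,6R)-6-methyldeca-2,4-dien-2-yl]oxolan-2-one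
Conditions: Pd(dppf)Cl2 (5 mol%), K3PO4 (3 equiv), THF/H2O 10:1, 40 °C
Reagents that add atoms: none
Why: Suzuki–Miyaura coupling of a vinyl iodide with an alkenylboronate proceeds with retention at both alkenes and gives the 2E,4E-diene under a base mild enough for the lactone.

Step 9
Reactants: 18 (4S,5S)-4-methyl-5-[(2E,4E,6R)-6-methyldeca-2,4-dien-2-yl]oxolan-2-one
Product: 21 (3RS,4R,5S)-3-bromo-4-methyl-5-[(2E,4E,6R)-6-methyldeca-2,4-dien-2-yl]oxolan-2-one, via lithium enolate 19 (not isolated), via silyl ketene acetal 20 (not isolated)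
Conditions: LiN(SiMe3)2 (1.1 equiv), THF, −78 °C; Me3SiCl (1.3 equiv); NBS (1.05 equiv), −78 °C
Reagents that add atoms: N-bromosuccinimide BrN1C(=O)CCC1=O
Why: Electrophilic α-bromination through the silyl ketene acetal, which is far more nucleophilic than the diene, gives the monobromide as a C3 epimer mixture that needs no control because step 13 passes through a planar radical.

Step 10
Reactants: 22 (E)-pent-2-en-4-yn-1-ol
Product: 24 (2E,4E)-5-iodo-4-methylpenta-2,4-dien-1-ol, via dienylalane 23 (not isolated)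
Conditions: AlMe3 (3 equiv), Cp2ZrCl2 (0.3 equiv), CH2Cl2, 0 °C to rt; then I2, THF, −30 to 0 °C
Reagents that add atoms: trimethylaluminium C[Al](C)C; iodine [I][I]
Why: Negishi carboalumination of the terminal alkyne of the enyne (syn addition, methyl internal) followed by iodinolysis with retention gives the 4E iodide while the existing 2E alkene is untouched.

Step 11
Reactants: 24 (2E,4E)-5-iodo-4-methylpenta-2,4-dien-1-ol
Product: 25 (2E,4E)-5-iodo-4-methylpenta-2,4-dienal
Conditions: MnO2 (15 equiv), CH2Cl2, rt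
Reagents that add atoms: none
Why: MnO2 allylic oxidation gives the dienal under neutral conditions without isomerising the diene.

Step 12
Reactants: 25 (2E,4E)-5-iodo-4-methylpenta-2,4-dienal; 26 but-3-en-2-one
Product: 29 (3R,4S,5E,7E)-4-hydroxy-8-iodo-3,7-dimethylocta-5,7-dien-2-one, via enolborinate 27 (not isolated), via boron aldolate 28 (not isolated)
Conditions: (+)-Ipc2BH [from (−)-α-pinene] (1.1 equiv), 26 (1.15 equiv), Et2O, 0 °C, 2 h; 25, −78 to −20 °C; pH 7 buffer, MeOH, H2O2, 0 °C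
Reagents that add atoms: none
Why: Reductive aldol reaction in which 1,4-hydroboration of the s-cis enone gives the Z-enolborinate on the ethyl side only, the Zimmerman–Traxler chair gives the 3,4-syn pair, and the isopinocampheyl groups from (−)-α-pinene direct attack on the Re face of the aldehyde, giving 3R,4S.

Step 13
Reactants: 21 (3RS,4R,5S)-3-bromo-4-methyl-5-[(2E,4E,6R)-6-methyldeca-2,4-dien-2-yl]oxolan-2-one; 29 (3R,4S,5E,7E)-4-hydroxy-8-iodo-3,7-dimethylocta-5,7-dien-2-one
Product: 31 (3S,4S,5S)-3-[(1E,3E,5S,6R)-5-hydroxy-2,6-dimethyl-7-oxoocta-1,3-dien-1-yl]-4-methyl-5-[(2E,4E,6R)-6-methyldeca-2,4-dien-2-yl]oxolan-2-one, via lactonyl radical 30 (not isolated)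
Conditions: NiBr2·glyme (10 mol%), 4,4'-di-tert-butyl-2,2'-bipyridine (12 mol%), Mn powder (3 equiv), NaI (0.25 equiv), DMA, 0 °C to rt; 29 (1.3 equiv), 21 added slowly
Reagents that add atoms: none
Why: Nickel-catalysed reductive cross-electrophile coupling in which low-valent nickel abstracts bromine from either epimer of 21 to give the planar α-lactonyl radical 30, which is captured by the alkenylnickel formed from 29 on the face anti to the 4-methyl group, and reductive elimination from trivalent nickel forms C3–C1′ with retention of the E alkene, giving the all-trans 3S lactone without protecting the hydroxy ketone.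

**Compound list**
1 | prop-2-yn-1-ol | C#CCO | starting material
2 | (E)-[3-(dimethylalumanyl)-2-methylprop-2-en-1-yl]oxy(dimethyl)alumane | C[Al](C)/C=C(\C)CO[Al](C)C | intermediate
3 | (E)-3-iodo-2-methylprop-2-en-1-ol | I/C=C(\C)CO | intermediate
4 | (E)-3-iodo-2-methylprop-2-enal | I/C=C(\C)C=O | intermediate
5 | (E)-but-2-ene | C/C=C/C | starting material
6 | (E)-but-2-en-1-ylpotassium | C/C=C/[CH2-].[K+] | intermediate
7 | potassium [(E)-but-2-en-1-yl](methoxy)bis(isopinocampheyl)borate, isopinocampheyl groups from (+)-α-pinene | CO[B-](C/C=C/C)([C@@H]1C[C@@H]2C[C@H]([C@H]1C)C2(C)C)[C@@H]1C[C@@H]2C[C@H]([C@H]1C)C2(C)C.[K+] | intermediate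
8 | [(E)-but-2-en-1-yl]bis(isopinocampheyl)borane, isopinocampheyl groups from (+)-α-pinene | C/C=C/CB([C@@H]1C[C@@H]2C[C@H]([C@H]1C)C2(C)C)[C@@H]1C[C@@H]2C[C@H]([C@H]1C)C2(C)C | intermediate
9 | bis(isopinocampheyl)borinate ester of 10 (boron on O3) | I/C=C(\C)[C@@H](OB([C@@H]1C[C@@H]2C[C@H]([C@H]1C)C2(C)C)[C@@H]1C[C@@H]2C[C@H]([C@H]1C)C2(C)C)[C@@H](C)C=C | intermediate
10 | (1E,3S,4S)-1-iodo-2,4-dimethylhexa-1,5-dien-3-ol | I/C=C(\C)[C@@H](O)[C@@H](C)C=C | intermediate
11 | 10 carrying a 9-borabicyclo[3.3.1]nonan-9-yl group on O3 and another on C6 (terminal carbon of the former vinyl group) | I/C=C(\C)[C@@H](OB1C2CCCC1CCC2)[C@@H](C)CCB1C2CCCC1CCC2 | intermediate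
12 | (3S,4S,5E)-6-iodo-3,5-dimethylhex-5-ene-1,4-diol | I/C=C(\C)[C@@H](O)[C@@H](C)CCO | intermediate
13 | (4S,5S)-5-[(1E)-1-iodoprop-1-en-2-yl]-4-methyloxolan-2-ol (anomer mixture) | I/C=C(\C)[C@H]1OC(O)C[C@@H]1C | intermediate
14 | (4S,5S)-5-[(1E)-1-iodoprop-1-en-2-yl]-4-methyloxolan-2-one | I/C=C(\C)[C@H]1OC(=O)C[C@@H]1C | intermediate
15 | (E)-1-bromohept-2-ene | CCCC/C=C/CBr | starting material
16 | (R)-3-methylhept-1-ene | CCCC[C@@H](C)C=C | intermediate
17 | 2-[(1E,3R)-3-methylhept-1-en-1-yl]-4,4,5,5-tetramethyl-1,3,2-dioxaborolane | CCCC[C@@H](C)/C=C/B1OC(C)(C)C(C)(C)O1 | intermediate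
18 | (4S,5S)-4-methyl-5-[(2E,4E,6R)-6-methyldeca-2,4-dien-2-yl]oxolan-2-one | CCCC[C@@H](C)/C=C/C=C(\C)[C@H]1OC(=O)C[C@@H]1C | intermediate
19 | lithium enolate of 18 | CCCC[C@@H](C)/C=C/C=C(\C)[C@H]1OC([O-])=C[C@@H]1C.[Li+] | intermediate
20 | trimethylsilyl ketene acetal of 18 (2-silyloxy-4,5-dihydrofuran, C4 and C5 unchanged) | CCCC[C@@H](C)/C=C/C=C(\C)[C@H]1OC(O[Si](C)(C)C)=C[C@@H]1C | intermediate
21 | (3RS,4R,5S)-3-bromo-4-methyl-5-[(2E,4E,6R)-6-methyldeca-2,4-dien-2-yl]oxolan-2-one | CCCC[C@@H](C)/C=C/C=C(\C)[C@H]1OC(=O)C(Br)[C@@H]1C | intermediate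
22 | (E)-pent-2-en-4-yn-1-ol | C#C/C=C/CO | starting material
23 | (2E,4E)-[5-(dimethylalumanyl)-4-methylpenta-2,4-dien-1-yl]oxy(dimethyl)alumane | C[Al](C)/C=C(C)/C=C/CO[Al](C)C | intermediate
24 | (2E,4E)-5-iodo-4-methylpenta-2,4-dien-1-ol | I/C=C(C)/C=C/CO | intermediate
25 | (2E,4E)-5-iodo-4-methylpenta-2,4-dienal | I/C=C(C)/C=C/C=O | intermediate
26 | but-3-en-2-one | CC(=O)C=C | starting material
27 | (Z)-but-2-en-2-yl bis(isopinocampheyl)borinate, isopinocampheyl groups from (−)-α-pinene | C/C=C(/C)OB([C@H]1C[C@H]2C[C@@H]([C@@H]1C)C2(C)C)[C@H]1C[C@H]2C[C@@H]([C@@H]1C)C2(C)C | intermediate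
28 | bis(isopinocampheyl)borinate ester of 29 (boron on O4) | I/C=C(C)/C=C/[C@H](OB([C@H]1C[C@H]2C[C@@H]([C@@H]1C)C2(C)C)[C@H]1C[C@H]2C[C@@H]([C@@H]1C)C2(C)C)[C@@H](C)C(C)=O | intermediate
29 | (3R,4S,5E,7E)-4-hydroxy-8-iodo-3,7-dimethylocta-5,7-dien-2-one | I/C=C(C)/C=C/[C@H](O)[C@@H](C)C(C)=O | intermediate
30 | (4S,5S)-4-methyl-5-[(2E,4E,6R)-6-methyldeca-2,4-dien-2-yl]-2-oxooxolan-3-yl radical | CCCC[C@@H](C)/C=C/C=C(\C)[C@H]1OC(=O)[CH][C@@H]1C | intermediate
31 | (3S,4S,5S)-3-[(1E,3E,5S,6R)-5-hydroxy-2,6-dimethyl-7-oxoocta-1,3-dien-1-yl]-4-methyl-5-[(2E,4E,6R)-6-methyldeca-2,4-dien-2-yl]oxolan-2-one | CCCC[C@@H](C)/C=C/C=C(\C)[C@H]1OC(=O)[C@@H](/C=C(C)/C=C/[C@H](O)[C@@H](C)C(C)=O)[C@@H]1C | target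

**Totals**
Total step count: 13. Longest linear sequence: 8 steps (1, 2, 3, 4, 5, 8, 9, 13).

**Three steps most likely to fail, with fallbacks**

Step 13 (radical coupling with the unprotected hydroxy ketone). The β-hydroxy ketone of 29 may not survive the reducing nickel/manganese medium (retro-aldol, Reformatsky-type attack of a metal enolate on the ketone), and β-hydride loss to the butenolide competes with capture. The fallback sets out from 21 and 24 and comes back at 31. The same nickel-catalysed radical coupling is run with the robust dienol 24 in place of 29 and gives (3S,4S,5S)-3-[(1E,3E)-5-hydroxy-2-methylpenta-1,3-dien-1-yl]-4-methyl-5-[(2E,4E,6R)-6-methyldeca-2,4-dien-2-yl]oxolan-2-one F1. MnO2 then gives the dienal lactone F2. The neutral reductive aldol with enolborinate 27 (from 26 and (+)-Ipc2BH) gives the boron aldolate F3, and its buffered H2O2 work-up gives 31. The aldol bond is thus formed last, so the radical step no longer carries the sensitive hydroxy ketone.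

Step 12 (reductive aldol: enantioselectivity and facial sense rest on analogy, and 85–90% ee is the realistic ceiling). The fallback sets out from 25 and comes back at 29 by an auxiliary-controlled Evans syn-aldol. Propanoyl chloride and lithiated (R)-4-benzyl-1,3-oxazolidin-2-one (n-BuLi, THF, −78 °C) give (R)-4-benzyl-3-propanoyl-1,3-oxazolidin-2-one F4. Bu2BOTf/iPr2NEt converts it into its Z dibutylboron enolate F5, which adds to 25 to give the boron aldolate F6 and, after H2O2, the syn adduct (R)-4-benzyl-3-[(2R,3S,4E,6E)-3-hydroxy-7-iodo-2,6-dimethylhepta-4,6-dienoyl]-1,3-oxazolidin-2-one F7. AlMe3/MeNHOMe·HCl gives the Weinreb amide F8, and MeMgBr (THF, 0 °C) gives 29.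

Step 9 (α-bromination next to an electron-rich diene; over-bromination or diene attack). The fallback sets out from 18 and comes back at 31, changing the radical precursor from a bromide to a redox-active ester. Lithium enolate 19 is quenched with CO2 to give (4S,5S)-4-methyl-5-[(2E,4E,6R)-6-methyldeca-2,4-dien-2-yl]-2-oxooxolane-3-carboxylic acid F9. N-Hydroxyphthalimide and N,N'-diisopropylcarbodiimide give the N-acyloxyphthalimide ester F10. Nickel-catalysed reductive decarboxylative alkenylation of F10 with 29 (NiBr2·glyme, 4,4'-di-tert-butyl-2,2'-bipyridine, Mn powder, DMA) passes through the same radical 30 and gives 31.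

**Further compounds**
F1 | step 13 | (3S,4S,5S)-3-[(1E,3E)-5-hydroxy-2-methylpenta-1,3-dien-1-yl]-4-methyl-5-[(2E,4E,6R)-6-methyldeca-2,4-dien-2-yl]oxolan-2-one | CCCC[C@@H](C)/C=C/C=C(\C)[C@H]1OC(=O)[C@@H](/C=C(C)/C=C/CO)[C@@H]1C
F2 | step 13 | (2E,4E)-4-methyl-5-{(3S,4S,5S)-4-methyl-5-[(2E,4E,6R)-6-methyldeca-2,4-dien-2-yl]-2-oxooxolan-3-yl}penta-2,4-dienal | CCCC[C@@H](C)/C=C/C=C(\C)[C@H]1OC(=O)[C@@H](/C=C(C)/C=C/C=O)[C@@H]1C
F3 | step 13 | bis(isopinocampheyl)borinate ester of 31 (boron on the side-chain oxygen, isopinocampheyl groups from (−)-α-pinene) | CCCC[C@@H](C)/C=C/C=C(\C)[C@H]1OC(=O)[C@@H](/C=C(C)/C=C/[C@H](OB([C@H]2C[C@H]3C[C@@H]([C@@H]2C)C3(C)C)[C@H]2C[C@H]3C[C@@H]([C@@H]2C)C3(C)C)[C@@H](C)C(C)=O)[C@@H]1C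
F4 | step 12 | (R)-4-benzyl-3-propanoyl-1,3-oxazolidin-2-one | CCC(=O)N1[C@H](Cc2ccccc2)COC1=O
F5 | step 12 | Z dibutylboron enolate of F4 | C/C=C(\OB(CCCC)CCCC)N1[C@H](Cc2ccccc2)COC1=O
F6 | step 12 | dibutylborinate ester of F7 | I/C=C(C)/C=C/[C@H](OB(CCCC)CCCC)[C@@H](C)C(=O)N1[C@H](Cc2ccccc2)COC1=O
F7 | step 12 | (R)-4-benzyl-3-[(2R,3S,4E,6E)-3-hydroxy-7-iodo-2,6-dimethylhepta-4,6-dienoyl]-1,3-oxazolidin-2-one | I/C=C(C)/C=C/[C@H](O)[C@@H](C)C(=O)N1[C@H](Cc2ccccc2)COC1=O
F8 | step 12 | (2R,3S,4E,6E)-3-hydroxy-7-iodo-N-methoxy-N,2,6-trimethylhepta-4,6-dienamide | I/C=C(C)/C=C/[C@H](O)[C@@H](C)C(=O)N(C)OC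
F9 | step 9 | (4S,5S)-4-methyl-5-[(2E,4E,6R)-6-methyldeca-2,4-dien-2-yl]-2-oxooxolane-3-carboxylic acid (C3 epimer mixture) | CCCC[C@@H](C)/C=C/C=C(\C)[C@H]1OC(=O)C(C(O)=O)[C@@H]1C
F10 | step 9 | 1,3-dioxoisoindolin-2-yl ester of F9 | CCCC[C@@H](C)/C=C/C=C(\C)[C@H]1OC(=O)C(C(=O)ON2C(=O)c3ccccc3C2=O)[C@@H]1C
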